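**Retrosynthetic overview**

1. The target is traced back, through hydrogenolysis of a benzyl ether and a catechol diphenylmethylene ketal, acetylation of the C20 hydroxyl and carboxylation of C6 (ortho-lithiation next to the ketal oxygen O7), to a protected 1-methyl-4-alkyltetralin.
2. Key disconnection: C1–C2 and C4a–C4 are cut in one operation. A lithiated (R)-benzylic carbamate (aromatic ring A with C1) and a pinacol boronic ester carrying a cis-oxetane (C2–C4, C11–C16, C20) are joined by a 1,2-metallate rearrangement (C1–C2). BF3 then lets ring A open the oxetane at C4 (C4a–C4), which closes the carbocycle (ring B) and frees the C20 hydroxyl.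
3. Enabling feature: on ring A, C4a is the only unsubstituted position ortho to C8a and is para to the catechol oxygen O7, so the ring is nucleophilic exactly there. C1 is a benzylic carbon, and C4–C11–C20–O is a 1,3-array, so the C20 oxygen can be tied back to C4 as an oxetane whose C4–O bond is the leaving group.
4. The oxetane boronic ester comes from an Evans syn-aldol of an N-acyl oxazolidinone with acrolein (sets C11 and the C4–O centre), then 1,3-diol, oxetane and hydroboration. C15 comes from (2R)-3-bromo-2-methylpropan-1-ol. The carbamate comes from CBS reduction of the ketal of 1-(2,3-dihydroxyphenyl)ethanone.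
5. Ring order: ring A is bought; the dioxole (protecting ring) and the oxetane (temporary ring) are made next; ring B is closed in the key step, which opens the oxetane; the dioxole is opened in the last step.

Key step: step 12

Assumption: locants follow the serrulatane skeleton (C1 = ring CH–CH3, C4 = ring CH carrying the side chain, C4a/C8a = ring-fusion carbons, C11 = side-chain CH carrying C20H2O, C15 = CH–CH3 next to C16H2OH); compounds 1, 3, 7, 10 and 17 are taken as purchasable.

**Route**

Step 1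
Reactants: 1 (2R)-3-bromo-2-methylpropan-1-ol
Product: 2 {[(2R)-3-bromo-2-methylpropoxy]methyl}benzene
Conditions: BnOC(=NH)CCl3, TfOH (cat.), cyclohexane/CH2Cl2, 0 °C to rt
Reagents that add atoms: benzyl 2,2,2-trichloroacetimidate, ClC(Cl)(Cl)C(=N)OCc1ccccc1
Why: Acid-catalysed O-benzylation with a trichloroacetimidate should protect the hydroxyl without the base that would cyclise the bromo alcohol; the stereocentre (future C15) is not touched.

Step 2
Reactants: 2 {[(2R)-3-bromo-2-methylpropoxy]methyl}benzene; 3 ethyl 4-bromobutanoate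
Product: 5 ethyl (6S)-7-(benzyloxy)-6-methylheptanoate, via Grignard reagent 4 (not isolated)
Conditions: Mg, THF, 40 °C; then 3, Li2CuCl4 (3 mol %), NMP, THF, 0 °C
Reagents that add atoms: none
Why: Grignard formation and copper-catalysed alkyl–alkyl coupling (Kochi-type, NMP additive) with the primary bromide of 3 should build C11–C14 while the ester survives at 0 °C; the stereocentre is untouched and only its descriptor changes.

Step 3
Reactants: 5 ethyl (6S)-7-(benzyloxy)-6-methylheptanoate
Product: 6 (6S)-7-(benzyloxy)-6-methylheptanoic acid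
Conditions: LiOH·H2O, THF/MeOH/H2O, rt; then 1 M HCl
Reagents that add atoms: lithium hydroxide, [Li+].[OH-]
Why: Ester saponification gives the acid needed for the auxiliary; no stereocentre is involved.

Step 4
Reactants: 6 (6S)-7-(benzyloxy)-6-methylheptanoic acid; 7 (4S)-4-benzyl-1,3-oxazolidin-2-one
Product: 9 (4S)-4-benzyl-3-[(6S)-7-(benzyloxy)-6-methylheptanoyl]-1,3-oxazolidin-2-one, via mixed pivalic anhydride 8 (not isolated)
Conditions: PivCl, Et3N, THF, −20 °C; then 7, LiCl, −20 °C to rt
Reagents that add atoms: none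
Why: N-Acylation of the oxazolidinone through the mixed anhydride attaches the Evans auxiliary; no new stereocentre.

Step 5
Reactants: 9 (4S)-4-benzyl-3-[(6S)-7-(benzyloxy)-6-methylheptanoyl]-1,3-oxazolidin-2-one; 10 acrolein
Product: 12 (4S)-4-benzyl-3-{(2S,3R)-2-[(4S)-5-(benzyloxy)-4-methylpentyl]-3-hydroxypent-4-enoyl}-1,3-oxazolidin-2-one, via boron enolate 11 (not isolated)
Conditions: Bu2BOTf, iPr2NEt, CH2Cl2, −78 to 0 °C; then 10, −78 to 0 °C; then pH 7 buffer, MeOH, H2O2, 0 °C
Reagents that add atoms: none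
Why: Evans syn-aldol reaction: the Z-boron enolate reacts through a Zimmerman–Traxler chair on the face remote from the auxiliary benzyl group, which should set C11 (2S) and the C4 carbinol (3R) in the syn relationship.

Step 6
Reactants: 12 syn-aldol imide
Product: 13 (2R,3R)-2-[(4S)-5-(benzyloxy)-4-methylpentyl]pent-4-ene-1,3-diol
Conditions: LiBH4, H2O (1 equiv), Et2O, 0 °C
Reagents that add atoms: none
Why: Reductive cleavage of the imide with LiBH4 gives the 1,3-diol and returns the auxiliary; the stereocentres are untouched.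

Step 7
Reactants: 13 (2R,3R)-2-[(4S)-5-(benzyloxy)-4-methylpentyl]pent-4-ene-1,3-diol
Product: 15 (2R,3R)-3-[(4S)-5-(benzyloxy)-4-methylpentyl]-2-ethenyloxetane (cis), via primary tosylate 14 (not isolated)
Conditions: n-BuLi (1.0 equiv), THF, 0 °C; TsCl (1.0 equiv); then n-BuLi (1.1 equiv), 0 to 60 °C
Reagents that add atoms: none
Why: Sulfonylation of the less hindered primary alkoxide and intramolecular Williamson etherification (4-exo-tet) by the secondary alkoxide should close the cis-oxetane; no bond to a stereocentre is broken, so C4 and C11 keep their configuration.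

Step 8
Reactants: 15 (2R,3R)-3-[(4S)-5-(benzyloxy)-4-methylpentyl]-2-ethenyloxetane
Product: 16 2-(2-{(2R,3R)-3-[(4S)-5-(benzyloxy)-4-methylpentyl]oxetan-2-yl}ethyl)-4,4,5,5-tetramethyl-1,3,2-dioxaborolane
Conditions: HBpin, [Ir(cod)Cl]2 (1.5 mol %), dppe (3 mol %), CH2Cl2, rt
Reagents that add atoms: pinacolborane, CC1(C)OBOC1(C)C
Why: Iridium-catalysed anti-Markovnikov hydroboration of the terminal alkene puts boron on the terminal carbon (future C2); stereocentres untouched.

Step 9
Reactants: 17 1-(2,3-dihydroxyphenyl)ethan-1-one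
Product: 18 1-(2,2-diphenyl-1,3-benzodioxol-4-yl)ethan-1-one
Conditions: Ph2CCl2, neat, 170 °C
Reagents that add atoms: dichlorodiphenylmethane, ClC(Cl)(c1ccccc1)c1ccccc1
Why: Thermal ketalisation of the catechol with a gem-dichloride gives the diphenylmethylene ketal, which masks both phenols until the final hydrogenolysis and later directs the C6 lithiation.

Step 10
Reactants: 18 1-(2,2-diphenyl-1,3-benzodioxol-4-yl)ethan-1-one
Product: 19 (1R)-1-(2,2-diphenyl-1,3-benzodioxol-4-yl)ethan-1-ol
Conditions: (S)-2-methyl-CBS-oxazaborolidine (10 mol %), BH3·SMe2, THF, −20 °C; MeOH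
Reagents that add atoms: none
Why: Corey–Bakshi–Shibata reduction: with the aryl group as the large substituent the (S)-oxazaborolidine should give the (R)-alcohol, the centre that is later relayed to C1.

Step 11
Reactants: 19 (1R)-1-(2,2-diphenyl-1,3-benzodioxol-4-yl)ethan-1-ol
Product: 20 (1R)-1-(2,2-diphenyl-1,3-benzodioxol-4-yl)ethyl N,N-di(propan-2-yl)carbamate
Conditions: iPr2NCOCl, Et3N, toluene, 110 °C
Reagents that add atoms: N,N-diisopropylcarbamoyl chloride, CC(C)N(C(C)C)C(Cl)=O
Why: O-Carbamoylation installs the group that directs and stabilises the benzylic lithiation and later serves as leaving group; the stereocentre is untouched.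

Step 12
Reactants: 20 (1R)-1-(2,2-diphenyl-1,3-benzodioxol-4-yl)ethyl N,N-di(propan-2-yl)carbamate; 16 oxetane pinacol boronic ester
Product: 24 (2S,6S)-7-(benzyloxy)-6-methyl-2-[(6S,9R)-9-methyl-2,2-diphenyl-9-(4,4,5,5-tetramethyl-1,3,2-dioxaborolan-2-yl)-6,7,8,9-tetrahydronaphtho[1,2-d][1,3]dioxol-6-yl]heptan-1-ol, via lithiated carbamate 21 (not isolated), via boronate complex 22 (not isolated), via tertiary boronic ester 23 (not isolated)
Conditions: s-BuLi, Et2O, −78 °C; 16, −78 °C to rt; then BF3·OEt2, CH2Cl2, −78 to −20 °C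
Reagents that add atoms: none
Why: Proposed new method: s-BuLi deprotonates 20 with retention to 21, borylation by 16 (retention) gives complex 22, and 1,2-migration of the primary alkyl group anti to the carbamate (inversion at C1) forms C1–C2 in 23; BF3 then activates the oxetane oxygen and ring carbon C4a attacks C4 from the back, forming C4a–C4 and releasing the C20 hydroxyl. The closest known reaction types are the lithiation–borylation of secondary benzylic carbamates with pinacol boronic esters and Lewis-acid epoxy-arene cyclisation; the closure on a secondary oxetane carbon and its telescoping with the rearrangement are the unprecedented parts. Ring B closes in SN2-type 6-exo-tet Friedel–Crafts mode. C1 is controlled by the configuration of 20 (stereospecific rearrangement; boron is replaced by hydrogen with retention in step 13), C4 by the C4–O configuration of the cis-oxetane (inversion), and C11 and C15 are carried in 16. The step needs attack at C4 instead of the primary oxetane carbon C20 and at C4a on the arene: attack at C20 would need an eight-membered ring, and C4a is the only free ortho position and is para to O7, so the tether and ring A secure both. The configurational stability of 21 at −78 °C in Et2O secures the enantiospecificity.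

Step 13
Reactants: 24 tetralin boronic ester
Product: 25 (2S,6S)-7-(benzyloxy)-6-methyl-2-[(6S,9R)-9-methyl-2,2-diphenyl-6,7,8,9-tetrahydronaphtho[1,2-d][1,3]dioxol-6-yl]heptan-1-ol
Conditions: CsF, H2O (1.1 equiv), 1,4-dioxane, 45 °C
Reagents that add atoms: none
Why: Fluoride-promoted protodeboronation of a tertiary benzylic boronic ester, which should proceed with retention, replaces boron at C1 by hydrogen and completes the (1R) centre.

Step 14
Reactants: 25 tetralin alcohol
Product: 27 (6S,9R)-6-[(2S,6S)-7-(benzyloxy)-1-hydroxy-6-methylheptan-2-yl]-9-methyl-2,2-diphenyl-6,7,8,9-tetrahydronaphtho[1,2-d][1,3]dioxole-4-carboxylic acid, via dilithio species 26 (not isolated)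
Conditions: n-BuLi (2.4 equiv), TMEDA, THF, −20 to 0 °C; then CO2, −78 °C to rt; 1 M HCl
Reagents that add atoms: carbon dioxide, O=C=O
Why: Directed ortho-metalation: after deprotonation of the hydroxyl, ketal oxygen O7 directs lithiation to C6, the only ring position ortho to an oxygen that still carries hydrogen, and carboxylation gives the acid.

Step 15
Reactants: 27 hydroxy acid
Product: 28 (6S,9R)-6-[(2S,6S)-1-(acetyloxy)-7-(benzyloxy)-6-methylheptan-2-yl]-9-methyl-2,2-diphenyl-6,7,8,9-tetrahydronaphtho[1,2-d][1,3]dioxole-4-carboxylic acid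
Conditions: Ac2O, pyridine, DMAP (cat.), CH2Cl2, 0 °C to rt; aq. NaHCO3, then 1 M HCl
Reagents that add atoms: acetic anhydride, CC(=O)OC(C)=O
Why: Acylation of the only free hydroxyl (C20) under nucleophilic catalysis; the carboxyl should be returned free by the aqueous work-up.

Step 16
Reactants: 28 acetate
Product: 29 (5R,8S)-8-[(2S,6S)-1-(acetyloxy)-7-hydroxy-6-methylheptan-2-yl]-3,4-dihydroxy-5-methyl-5,6,7,8-tetrahydronaphthalene-2-carboxylic acid
Conditions: H2 (1 atm), 10% Pd/C, EtOAc/MeOH, rt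
Reagents that add atoms: none
Why: Hydrogenolysis over palladium should cleave the benzyl ether and the diphenylmethylene ketal in one operation and leave the acetate, the acid and all four stereocentres untouched.

**Compound list**

1 | (2R)-3-bromo-2-methylpropan-1-ol | BrC[C@H](C)CO | starting material
2 | {[(2R)-3-bromo-2-methylpropoxy]methyl}benzene | BrC[C@H](C)COCc1ccccc1 | intermediate
3 | ethyl 4-bromobutanoate | CCOC(=O)CCCBr | starting material
4 | [(2R)-3-(benzyloxy)-2-methylpropyl]magnesium bromide | Br[Mg]C[C@H](C)COCc1ccccc1 | intermediate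
5 | ethyl (6S)-7-(benzyloxy)-6-methylheptanoate | CCOC(=O)CCCC[C@H](C)COCc1ccccc1 | intermediate
6 | (6S)-7-(benzyloxy)-6-methylheptanoic acid | OC(=O)CCCC[C@H](C)COCc1ccccc1 | intermediate
7 | (4S)-4-benzyl-1,3-oxazolidin-2-one | O=C1OC[C@H](Cc2ccccc2)N1 | starting material
8 | (6S)-7-(benzyloxy)-6-methylheptanoic pivalic anhydride | CC(C)(C)C(=O)OC(=O)CCCC[C@H](C)COCc1ccccc1 | intermediate
9 | (4S)-4-benzyl-3-[(6S)-7-(benzyloxy)-6-methylheptanoyl]-1,3-oxazolidin-2-one | O=C(CCCC[C@H](C)COCc1ccccc1)N1[C@@H](Cc2ccccc2)COC1=O | intermediate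
10 | acrolein (prop-2-enal) | C=CC=O | starting material
11 | (Z)-dibutylboron enolate of 9 | CCCCB(CCCC)O/C(N1[C@@H](Cc2ccccc2)COC1=O)=C\CCC[C@H](C)COCc1ccccc1 | intermediate
12 | (4S)-4-benzyl-3-{(2S,3R)-2-[(4S)-5-(benzyloxy)-4-methylpentyl]-3-hydroxypent-4-enoyl}-1,3-oxazolidin-2-one | O=C(N1[C@@H](Cc2ccccc2)COC1=O)[C@@H](CCC[C@H](C)COCc1ccccc1)[C@@H](C=C)O | intermediate
13 | (2R,3R)-2-[(4S)-5-(benzyloxy)-4-methylpentyl]pent-4-ene-1,3-diol | OC[C@@H](CCC[C@H](C)COCc1ccccc1)[C@@H](C=C)O | intermediate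
14 | (2R,3R)-2-[(4S)-5-(benzyloxy)-4-methylpentyl]-3-hydroxypent-4-en-1-yl 4-methylbenzenesulfonate | Cc1ccc(cc1)S(=O)(=O)OC[C@@H](CCC[C@H](C)COCc1ccccc1)[C@@H](C=C)O | intermediate
15 | (2R,3R)-3-[(4S)-5-(benzyloxy)-4-methylpentyl]-2-ethenyloxetane (cis) | C1[C@@H](CCC[C@H](C)COCc2ccccc2)[C@@H](C=C)O1 | intermediate
16 | 2-(2-{(2R,3R)-3-[(4S)-5-(benzyloxy)-4-methylpentyl]oxetan-2-yl}ethyl)-4,4,5,5-tetramethyl-1,3,2-dioxaborolane | CC1(C)OB(CC[C@H]2OC[C@H]2CCC[C@H](C)COCc2ccccc2)OC1(C)C | intermediate
17 | 1-(2,3-dihydroxyphenyl)ethan-1-one | CC(=O)c1cccc(O)c1O | starting material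
18 | 1-(2,2-diphenyl-1,3-benzodioxol-4-yl)ethan-1-one | CC(=O)c1cccc2OC(c3ccccc3)(c3ccccc3)Oc12 | intermediate
19 | (1R)-1-(2,2-diphenyl-1,3-benzodioxol-4-yl)ethan-1-ol | C[C@@H](O)c1cccc2OC(c3ccccc3)(c3ccccc3)Oc12 | intermediate
20 | (1R)-1-(2,2-diphenyl-1,3-benzodioxol-4-yl)ethyl N,N-di(propan-2-yl)carbamate | CC(C)N(C(C)C)C(=O)O[C@H](C)c1cccc2OC(c3ccccc3)(c3ccccc3)Oc12 | intermediate
21 | benzylic α-lithio derivative of 20 (configuration retained) | CC(C)N(C(C)C)C(=O)O[C@]([Li])(C)c1cccc2OC(c3ccccc3)(c3ccccc3)Oc12 | intermediate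
22 | lithium boronate complex of 21 and 16 | CC(C)N(C(C)C)C(=O)O[C@]([B-]1(CC[C@H]2OC[C@H]2CCC[C@H](C)COCc2ccccc2)OC(C)(C)C(C)(C)O1)(C)c1cccc2OC(c3ccccc3)(c3ccccc3)Oc12.[Li+] | intermediate
23 | 2-[(2R)-2-(2,2-diphenyl-1,3-benzodioxol-4-yl)-4-{(2R,3R)-3-[(4S)-5-(benzyloxy)-4-methylpentyl]oxetan-2-yl}butan-2-yl]-4,4,5,5-tetramethyl-1,3,2-dioxaborolane | CC1(C)OB(OC1(C)C)[C@@](C)(CC[C@H]1OC[C@H]1CCC[C@H](C)COCc1ccccc1)c1cccc2OC(c3ccccc3)(c3ccccc3)Oc12 | intermediate
24 | (2S,6S)-7-(benzyloxy)-6-methyl-2-[(6S,9R)-9-methyl-2,2-diphenyl-9-(4,4,5,5-tetramethyl-1,3,2-dioxaborolan-2-yl)-6,7,8,9-tetrahydronaphtho[1,2-d][1,3]dioxol-6-yl]heptan-1-ol | OC[C@@H](CCC[C@H](C)COCc1ccccc1)[C@@H]1CC[C@@](B2OC(C)(C)C(C)(C)O2)(C)c2c1ccc1OC(c3ccccc3)(c3ccccc3)Oc21 | intermediate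
25 | (2S,6S)-7-(benzyloxy)-6-methyl-2-[(6S,9R)-9-methyl-2,2-diphenyl-6,7,8,9-tetrahydronaphtho[1,2-d][1,3]dioxol-6-yl]heptan-1-ol | OC[C@@H](CCC[C@H](C)COCc1ccccc1)[C@@H]1CC[C@@H](C)c2c1ccc1OC(c3ccccc3)(c3ccccc3)Oc21 | intermediate
26 | C6-lithio lithium alkoxide of 25 | [Li]OC[C@@H](CCC[C@H](C)COCc1ccccc1)[C@@H]1CC[C@@H](C)c2c1cc([Li])c1OC(c3ccccc3)(c3ccccc3)Oc21 | intermediate
27 | (6S,9R)-6-[(2S,6S)-7-(benzyloxy)-1-hydroxy-6-methylheptan-2-yl]-9-methyl-2,2-diphenyl-6,7,8,9-tetrahydronaphtho[1,2-d][1,3]dioxole-4-carboxylic acid | OC[C@@H](CCC[C@H](C)COCc1ccccc1)[C@@H]1CC[C@@H](C)c2c1cc(C(=O)O)c1OC(c3ccccc3)(c3ccccc3)Oc21 | intermediate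
28 | (6S,9R)-6-[(2S,6S)-1-(acetyloxy)-7-(benzyloxy)-6-methylheptan-2-yl]-9-methyl-2,2-diphenyl-6,7,8,9-tetrahydronaphtho[1,2-d][1,3]dioxole-4-carboxylic acid | CC(=O)OC[C@@H](CCC[C@H](C)COCc1ccccc1)[C@@H]1CC[C@@H](C)c2c1cc(C(=O)O)c1OC(c3ccccc3)(c3ccccc3)Oc21 | intermediate
29 | (5R,8S)-8-[(2S,6S)-1-(acetyloxy)-7-hydroxy-6-methylheptan-2-yl]-3,4-dihydroxy-5-methyl-5,6,7,8-tetrahydronaphthalene-2-carboxylic acid | CC(=O)OC[C@@H](CCC[C@H](C)CO)[C@@H]1CC[C@@H](C)c2c1cc(C(=O)O)c(O)c2O | target

**Step count and risks**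

Total step count: 16. Longest linear sequence: 13 steps (steps 1–8, then 12–16); the carbamate branch (steps 9–11) joins at step 12.

Steps most likely to fail:

Step 12 (the labelled key step). The BF3-activated oxetane may ionise before C4a attacks from the back, which would lead to hydride shift from C11 or elimination instead of ring closure. Reversible formation of complex 22 may erode the configuration at C1, and the Lewis acid may cleave the ketal. The fallback uses known reactions only, sets out from diol 13 and comes back at 25. Diol 13 is converted with 2,2-dimethoxypropane/PPTS into the acetonide F1. Hydroboration (HBpin, [Ir(cod)Cl]2/dppe) gives the boronic ester F2. Homologation with lithiated 20 (s-BuLi, Et2O, −78 °C to rt) gives the tertiary boronic ester F3, and protodeboronation (CsF, H2O) gives the acyclic acetonide F4. PPTS/MeOH frees the diol F5, TBSCl/imidazole silylates the primary hydroxyl to the silyl ether F6, and Dess–Martin oxidation gives the ketone F7. Bradsher-type cyclodehydration (TsOH, toluene, 60 °C) closes C4a–C4 as the dihydronaphthalene F8, and TBAF frees the homoallylic alcohol F9. Hydroxyl-directed hydrogenation (H2, [Ir(cod)(PCy3)(py)]PF6, CH2Cl2) should then add hydrogen to the face of C3=C4 that carries the C20 hydroxyl and give 25.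

Step 13. Protodeboronation of the hindered cyclic tertiary boronate may be slow, or may pass through a free benzylic carbanion that is protonated with partial loss of configuration at C1. The fallback changes the order of events, sets out from 20 and 16 and comes back at 25. Step 12 is stopped before the Lewis acid and the acyclic boronic ester 23 is isolated. It is protodeboronated (CsF, H2O, dioxane), where this reaction is best precedented, to the open-chain oxetane F10, and only then is the ring closed with BF3·OEt2 to give 25.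

Step 14. Deprotonation next to the benzyl ether oxygen or at the benzylic ring carbons may compete with ring lithiation, and lithiation of the alkoxide-bearing substrate may be incomplete. The fallback brings in the carboxyl carbon by electrophilic formylation of the free catechol, sets out from 25 and comes back at 29. Alcohol 25 is acetylated (Ac2O, pyridine) to the acetate F11, and hydrogenolysis (H2, 10% Pd/C) gives the catechol F12. Magnesium-mediated ortho-formylation (MgCl2, Et3N, paraformaldehyde, MeCN, reflux), for which C6 is the only position ortho to a phenol, gives the salicylaldehyde F13. Pinnick oxidation (NaClO2, NaH2PO4, 2-methyl-2-butene) then gives 29.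

Further compounds

F1 | step 12 | (4R,5R)-5-[(4S)-5-(benzyloxy)-4-methylpentyl]-4-ethenyl-2,2-dimethyl-1,3-dioxane | CC1(C)OC[C@@H](CCC[C@H](C)COCc2ccccc2)[C@@H](C=C)O1
F2 | step 12 | pinacol boronic ester from anti-Markovnikov hydroboration of F1 | CC1(C)OC[C@@H](CCC[C@H](C)COCc2ccccc2)[C@@H](CCB2OC(C)(C)C(C)(C)O2)O1
F3 | step 12 | tertiary benzylic pinacol boronic ester of the acetonide series (R at the boron-bearing carbon) | CC1(C)OC[C@@H](CCC[C@H](C)COCc2ccccc2)[C@@H](CC[C@@](B2OC(C)(C)C(C)(C)O2)(C)c2cccc3OC(c4ccccc4)(c4ccccc4)Oc23)O1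
F4 | step 12 | acyclic acetonide with (R)-CH(CH3)Ar terminus | CC1(C)OC[C@@H](CCC[C@H](C)COCc2ccccc2)[C@@H](CC[C@@H](C)c2cccc3OC(c4ccccc4)(c4ccccc4)Oc23)O1
F5 | step 12 | (2R,3R,6R)-2-[(4S)-5-(benzyloxy)-4-methylpentyl]-6-(2,2-diphenyl-1,3-benzodioxol-4-yl)heptane-1,3-diol | OC[C@@H](CCC[C@H](C)COCc1ccccc1)[C@H](O)CC[C@@H](C)c1cccc2OC(c3ccccc3)(c3ccccc3)Oc12
F6 | step 12 | primary tert-butyldimethylsilyl ether of F5 | CC(C)(C)[Si](C)(C)OC[C@@H](CCC[C@H](C)COCc1ccccc1)[C@H](O)CC[C@@H](C)c1cccc2OC(c3ccccc3)(c3ccccc3)Oc12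
F7 | step 12 | ketone from oxidation of the secondary hydroxyl of F6 | CC(C)(C)[Si](C)(C)OC[C@@H](CCC[C@H](C)COCc1ccccc1)C(=O)CC[C@@H](C)c1cccc2OC(c3ccccc3)(c3ccccc3)Oc12
F8 | step 12 | 8,9-dihydronaphtho[1,2-d][1,3]dioxole with C3=C4 double bond, silyl ether | CC(C)(C)[Si](C)(C)OC[C@@H](CCC[C@H](C)COCc1ccccc1)C1=CC[C@@H](C)c2c1ccc1OC(c3ccccc3)(c3ccccc3)Oc21
F9 | step 12 | homoallylic alcohol from desilylation of F8 | OC[C@@H](CCC[C@H](C)COCc1ccccc1)C1=CC[C@@H](C)c2c1ccc1OC(c3ccccc3)(c3ccccc3)Oc21
F10 | step 13 | 4-[(2R)-4-{(2R,3R)-3-[(4S)-5-(benzyloxy)-4-methylpentyl]oxetan-2-yl}butan-2-yl]-2,2-diphenyl-1,3-benzodioxole | C[C@H](CC[C@H]1OC[C@H]1CCC[C@H](C)COCc1ccccc1)c1cccc2OC(c3ccccc3)(c3ccccc3)Oc12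
F11 | step 14 | C20 acetate of 25 | CC(=O)OC[C@@H](CCC[C@H](C)COCc1ccccc1)[C@@H]1CC[C@@H](C)c2c1ccc1OC(c3ccccc3)(c3ccccc3)Oc21
F12 | step 14 | free catechol with C20 acetate and C16 hydroxyl | CC(=O)OC[C@@H](CCC[C@H](C)CO)[C@@H]1CC[C@@H](C)c2c1ccc(O)c2O
F13 | step 14 | C6 aldehyde of F12 | CC(=O)OC[C@@H](CCC[C@H](C)CO)[C@@H]1CC[C@@H](C)c2c1cc(C=O)c(O)c2O
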